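The leftover is what has to be judged. At the last reading of the maple run, 14 h, E stands at 83.9 mM out of 120 mM of Z charged, so 36.1 mM of Z has not turned. The larch run repeats the maple charge and is read at 56 h: does that leftover turn?

| flask | Z | G | time |
|---|---|---|---|
| maple | 120 mM | 9.60 mM |  |
| ash | 48.0 mM | 9.60 mM |  |
| alder | 120 mM | 19.0 mM |  |
| cedar | 180 mM | 9.60 mM |  |
| larch | 120 mM | 9.60 mM | 56 h |

| maple run: time / h | maple run: [E] / mM | ash run: time / h | ash run: [E] / mM | alder run: time / h | alder run: [E] / mM | cedar run: time / h | cedar run: [E] / mM |
|---|---|---|---|---|---|---|---|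
| 1.1 | 8.4 | 1.1 | 6.8 | 1.1 | 16.0 | 1.1 | 8.2 |
| 3.2 | 37.1 | 3.2 | 30.4 | 3.2 | 69.8 | 3.2 | 37.5 |
| 6.2 | 64.9 | 6.2 | 45.4 | 6.2 | 113.3 | 6.2 | 66.2 |
| 9.8 | 78.9 | 9.8 | 49.1 | 9.8 | 120.3 | 9.8 | 80.0 |
| 14 | 83.9 | 14 | 48.0 | 14 | 119.8 | 14 | 84.4 |

(scatter of a reading: 0.4 mM)

- Overall: Z -> E, with G as catalyst.
- Constant volume, constant temperature.
- A reading of a species includes what of it is bound.
- An order is taken over about fifteen percent of the charge, up and down.

* order of the initial rate in [G], near the charge of the maple run, the rate being that where two percent of its Z are E
* order of the initial rate in [Z], near the charge of the maple run, the rate being that where two percent of its Z are E (one fixed amount of E, the same in the runs compared)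
* the ash run starts with 72.0 mM less of Z than the maple run, and with no E. Compared where both hold the same amount of Z, once fifteen percent of what the ash run was charged with has turned into E, is the ash run faster, slower or alike (within a tenth)?
* E in the larch run at 56 h, as a share of the Z charged

Two chemists disagree. The first holds that Z is the limiting reagent and that the maple run is merely slowing towards the end of its Z. The ash run read 48.0 mM from 48.0 mM of Z, and the alder run 119.8 mM from 120 mM. The maple run still gained 1.19 mM h⁻¹ over its last interval. At that pace its leftover needs 30.3 h, less than the 42.0 h the larch run has after 14 h, so she expects E in the larch run to reach the Z charged.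

The second holds that G has a working life. The cedar run, with 95.6 mM of Z unturned at 14 h, gained 1.05 mM h⁻¹ over its last interval, against 1.19 mM h⁻¹ in the maple run with its smaller leftover, a gap of 0.140 mM h⁻¹ that a scatter of 0.4 mM on each reading can produce. The maple gain itself fell from 3.89 mM h⁻¹ to 1.19 mM h⁻¹, a reading of 0.304 h⁻¹ for the decay. Carried past the last reading, that decay gives an estimated tail of 2.07 mM, so this side puts the end of the maple run near 86.0 mM.

My reckoning joins the two ends. Call the E made per G charged the allowance, read here as 8.96. This allowance is what chemists call a turnover number. At this temperature and for charges like these, I take final E as the smaller of the Z charge and the allowance times the G charge. For the larch run this gives 71.6% of the Z charged.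

The forecast takes the second side, “maple and cedar both stall near 85 mM whatever the Z charge, while ash and alder finish completely”, with 71.5%, orders of 0.58 in G and 0.07 in Z, and the ash run faster.

The simulation gives 71.9%, orders of 0.60 and 0.057, and the ash run faster, at 5.2 times the maple rate. The forecast parts from it on the order in Z.

    Lx + Z ⇌ GZ, settled at all times (76.60 M⁻¹)
    GZ → E + Lx (3.463 h⁻¹)
    G → Lx (0.6300 h⁻¹)
    GZ → Rx + Z (0.3852 h⁻¹)

In the maple charge, G turned into Lx with a constant of 0.630 h⁻¹ from the start, and over the same hours the GZ formed from Lx gave E with a constant of 3.46 h⁻¹ and Rx with one of 0.385 h⁻¹, 8.99 to one. The first chemist's view holds in the alder run, where the allowance on 19.0 mM of G comes to 170 mM, more than its 120 mM of Z, and E read 119.8 mM at 14 h. In the larch run the allowance comes to 86.0 mM, less than its 120 mM of Z, and at 56 h the Z unturned is 33.7 mM.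

(The numbers in the tables were generated by integration with constants of no real substance.)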